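**Retrosynthetic overview**

1. Target numbering: C1 (acetyl), C2 (sec-butyl), C3=C4, C4a, C5 (OH), C6 (acyloxy), C7, C8 (methyl), C8a. The strategy rests on the cis C3=C4 alkene of ring A, which can act as the tether, and on ring B (oxygens at C5 and C6, methyl at C8), which is a masked cyclohexene silyl enol ether.
2. Late stage: C5-OH from the C5 ketone; C6 ester and C5 ketone from Rubottom oxidation of the C5=C6 silyl enol ether; C8 methyl from a C8 ester; the side-chain acid is carried as a silyl-protected primary alcohol.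
3. Key disconnection: bonds C4a–C8a and C7–C8, an intramolecular Diels–Alder reaction of the 2-siloxy diene C4a=C5–C6=C7 with the (E)-enoate C8a=C8 in tetraene 35.
4. Tetraene 35 comes from a Z-Wittig reaction at C3=C4 and an HWE reaction at C8a=C8 on an acyclic C1/C2 core. The core comes from an Ireland–Claisen rearrangement (bond C1–C2) of a Z-allylic ester built from (R)-2-methylbutanoic acid, ethyl (S)-lactate and the acetoacetate ketal.
5. Ring order: both rings form in one step, ring B as the cycloadduct and ring A as the tether ring.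

Key step: step 24

Remark (assumption): locants C1–C8a in names follow the target numbering above. C5 of 26–33 is racemic, so 32 and 33 are C5-epimer mixtures; this is harmless because C5 becomes a ketone in step 22.

**Route**

Step 1
Reactants: 1 (R)-2-methylbutanoic acid
Product: 2 (R)-2-methylbutan-1-ol
Conditions: LiAlH4, Et2O, 0 °C → rt
Reagents that add atoms: none
Why: Hydride reduction of the acid to the primary alcohol; the α-stereocentre is safe because the carboxylate does not enolise.

Step 2
Reactants: 2 (R)-2-methylbutan-1-ol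
Product: 3 (R)-1-iodo-2-methylbutane
Conditions: I2, PPh3, imidazole, CH2Cl2, 0 °C → rt
Reagents that add atoms: iodine, II
Why: Appel-type iodination, an SN2 displacement at the primary carbon that leaves the neighbouring stereocentre untouched.

Step 3
Reactants: 3 (R)-1-iodo-2-methylbutane
Product: 4 [(R)-2-methylbutyl]triphenylphosphonium iodide
Conditions: PPh3, MeCN, reflux, 48 h
Reagents that add atoms: triphenylphosphine, c1ccc(cc1)P(c1ccccc1)c1ccccc1
Why: SN2 quaternisation of phosphorus by the primary iodide, slow for the β-branched halide but standard for this salt type.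

Step 4
Reactants: 5 ethyl (S)-lactate
Product: 6 ethyl (S)-2-(tert-butyldimethylsilyloxy)propanoate
Conditions: TBSCl, imidazole, DMF, rt
Reagents that add atoms: tert-butyldimethylsilyl chloride, CC(C)(C)[Si](C)(C)Cl
Why: Silylation of the secondary alcohol under imidazole catalysis, without touching the stereocentre.

Step 5
Reactants: 6 ethyl (S)-2-(tert-butyldimethylsilyloxy)propanoate
Product: 7 (S)-2-(tert-butyldimethylsilyloxy)propanal
Conditions: i-Bu2AlH (1.05 equiv), Et2O, −78 °C; aqueous work-up at low temperature, used crude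
Reagents that add atoms: none
Why: Partial ester reduction through the aluminium hemiacetal that is stable at −78 °C, the usual route to configurationally intact O-silyl lactaldehyde.

Step 6
Reactants: 4 [(R)-2-methylbutyl]triphenylphosphonium iodide; 7 (S)-2-(tert-butyldimethylsilyloxy)propanal
Product: 9 tert-butyldimethylsilyl ether of (2S,3Z,5R)-5-methylhept-3-en-2-ol, via ylide 8 (not isolated)
Conditions: NaN(SiMe3)2, THF, −78 → 0 °C; then 7, −78 °C → rt
Reagents that add atoms: none
Why: Wittig olefination of a non-stabilised ylide under lithium-free conditions gives the Z-alkene through the kinetically formed cis-oxaphosphetane; neither existing stereocentre is acidic enough to be disturbed at −78 °C.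

Step 7
Reactants: 9 tert-butyldimethylsilyl ether of (2S,3Z,5R)-5-methylhept-3-en-2-ol
Product: 10 (2S,3Z,5R)-5-methylhept-3-en-2-ol
Conditions: HF·pyridine, pyridine, THF, 0 °C → rt
Reagents that add atoms: none
Why: Fluoride-driven Si–O cleavage under buffered conditions that cannot ionise or transpose the allylic alcohol.

Step 8
Reactants: 11 ethyl 2-(2-methyl-1,3-dioxolan-2-yl)acetate
Product: 12 2-(2-methyl-1,3-dioxolan-2-yl)acetic acid
Conditions: LiOH·H2O, THF/H2O, rt; then 1 M HCl to pH 4, 0 °C
Reagents that add atoms: lithium hydroxide, [Li+].[OH-]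
Why: Saponification of the ester; the base-stable ketal survives and the cold, mild acidification avoids ketal hydrolysis.

Step 9
Reactants: 10 (2S,3Z,5R)-5-methylhept-3-en-2-ol; 12 2-(2-methyl-1,3-dioxolan-2-yl)acetic acid
Product: 13 (2S,3Z,5R)-5-methylhept-3-en-2-yl 2-(2-methyl-1,3-dioxolan-2-yl)acetate
Conditions: EDC·HCl, DMAP, CH2Cl2, 0 °C → rt
Reagents that add atoms: none
Why: Steglich esterification with retention at the carbinol carbon, since the C–O bond of the alcohol is not broken.

Step 10
Reactants: 13 (2S,3Z,5R)-5-methylhept-3-en-2-yl 2-(2-methyl-1,3-dioxolan-2-yl)acetate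
Product: 16 (2R,3S,4E)-3-[(2R)-butan-2-yl]-2-(2-methyl-1,3-dioxolan-2-yl)hex-4-enoic acid, via silyl ketene acetal 14 (not isolated), via trimethylsilyl ester 15 (not isolated)
Conditions: LiN(i-Pr)2, Me3SiCl (present from the start), THF–DMPU 4:1, −78 °C; then 50 °C; aq. NaHCO3/MeOH, then pH 4
Reagents that add atoms: none
Why: Ireland–Claisen rearrangement: in the dissociating medium the ester gives the Z(O) enolate (dioxolanyl cis to the O-metal, which chelation by a dioxolane oxygen would only reinforce) and is trapped at once as 14 before β-elimination can occur; the chair transition state with the carbinol methyl equatorial, the sec-butyl of the Z-alkene axial and the dioxolanyl equatorial forms C1–C2 with the anti relationship, transfers the (S)-carbinol chirality to both new centres and leaves an (E)-propenyl group.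

Step 11
Reactants: 16 (2R,3S,4E)-3-[(2R)-butan-2-yl]-2-(2-methyl-1,3-dioxolan-2-yl)hex-4-enoic acid
Product: 17 (4E)-3-[(2R)-butan-2-yl]-2-(2-methyl-1,3-dioxolan-2-yl)hex-4-en-1-ol (C1 and C2 of the target as in 16)
Conditions: LiAlH4, THF, 0 °C → rt
Reagents that add atoms: none
Why: Hydride reduction of the acid to the primary alcohol (the future C8a); ketal and alkene are inert.

Step 12
Reactants: 17 primary alcohol
Product: 18 (4E)-3-[(2R)-butan-2-yl]-2-(2-methyl-1,3-dioxolan-2-yl)hex-4-enal
Conditions: Dess–Martin periodinane, NaHCO3, CH2Cl2, 0 °C → rt; used crude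
Reagents that add atoms: none
Why: Dess–Martin oxidation under buffered, non-basic conditions, so the α-stereocentre (C1) next to the ketal neither epimerises nor eliminates.

Step 13
Reactants: 18 aldehyde; 19 trimethyl phosphonoacetate
Product: 20 methyl (2E,6E)-5-[(2R)-butan-2-yl]-4-(2-methyl-1,3-dioxolan-2-yl)octa-2,6-dienoate
Conditions: LiCl, DBU, MeCN, 0 °C → rt
Reagents that add atoms: trimethyl phosphonoacetate 19, COC(=O)CP(=O)(OC)OC
Why: Horner–Wadsworth–Emmons olefination under Masamune–Roush conditions, which are mild enough for the epimerisable aldehyde and give the (E)-enoate C8a=C8.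

Step 14
Reactants: 20 dienoate
Product: 22 methyl (2E)-5-[(2R)-butan-2-yl]-4-(2-methyl-1,3-dioxolan-2-yl)-6-oxohex-2-enoate, via ozonide 21 (not isolated)
Conditions: O3, CH2Cl2, −78 °C, stopped at the first blue tint; then PPh3, −78 °C → rt; used at once
Reagents that add atoms: ozone, [O-][O+]=O
Why: Ozonolysis is electrophilic and so attacks the electron-rich 1,2-dialkyl propenyl alkene well before the electron-poor enoate; reductive work-up gives the C3 aldehyde.

Step 15
Reactants: 23 ethyl acetate; 24 acrolein
Product: 26 ethyl 3-hydroxypent-4-enoate (racemic), via lithium enolate 25 (not isolated)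
Conditions: LiN(i-Pr)2, THF, −78 °C; then acrolein, −78 °C; AcOH quench
Reagents that add atoms: none
Why: Aldol addition of the lithium ester enolate, which adds 1,2 to acrolein at low temperature.

Step 16
Reactants: 26 ethyl 3-hydroxypent-4-enoate
Product: 27 ethyl 3-(tert-butyldimethylsilyloxy)pent-4-enoate
Conditions: TBSCl, imidazole, DMF, rt
Reagents that add atoms: tert-butyldimethylsilyl chloride, CC(C)(C)[Si](C)(C)Cl
Why: Silylation of the allylic alcohol, which also blocks retro-aldol and elimination in the next steps.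

Step 17
Reactants: 27 ethyl 3-(tert-butyldimethylsilyloxy)pent-4-enoate
Product: 28 3-(tert-butyldimethylsilyloxy)pent-4-en-1-ol
Conditions: i-Bu2AlH (2.3 equiv), CH2Cl2, −78 → 0 °C
Reagents that add atoms: none
Why: Full reduction of the ester to the primary alcohol by the aluminium hydride, without silyl migration in the non-basic medium.

Step 18
Reactants: 28 3-(tert-butyldimethylsilyloxy)pent-4-en-1-ol
Product: 29 tert-butyl[(5-iodopent-1-en-3-yl)oxy]dimethylsilane
Conditions: I2, PPh3, imidazole, CH2Cl2, 0 °C
Reagents that add atoms: iodine, II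
Why: Appel-type iodination of the primary alcohol by SN2 displacement.

Step 19
Reactants: 29 primary iodide
Product: 30 [3-(tert-butyldimethylsilyloxy)pent-4-en-1-yl]triphenylphosphonium iodide
Conditions: PPh3, NaHCO3 (trace), MeCN, 80 °C
Reagents that add atoms: triphenylphosphine, c1ccc(cc1)P(c1ccccc1)c1ccccc1
Why: SN2 quaternisation of phosphorus by the unhindered primary iodide.

Step 20
Reactants: 22 C3 aldehyde; 30 phosphonium iodide
Product: 32 methyl (2E,6Z)-5-[(2R)-butan-2-yl]-9-(tert-butyldimethylsilyloxy)-4-(2-methyl-1,3-dioxolan-2-yl)undeca-2,6,10-trienoate, via ylide 31 (not isolated)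
Conditions: NaN(SiMe3)2, THF, −78 → −20 °C; then 22, −78 → 0 °C
Reagents that add atoms: none
Why: Z-selective Wittig olefination of a non-stabilised ylide (the silyloxy group sits γ to the ylide carbon and cannot eliminate); at −78 °C the aldehyde reacts far faster than the enoate and C2 should not epimerise.

Step 21
Reactants: 32 silyl ether
Product: 33 methyl (2E,6Z)-5-[(2R)-butan-2-yl]-9-hydroxy-4-(2-methyl-1,3-dioxolan-2-yl)undeca-2,6,10-trienoate
Conditions: HF·pyridine, pyridine, THF, 0 °C → rt
Reagents that add atoms: none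
Why: Buffered fluoride desilylation that spares the ketal and the enoate.

Step 22
Reactants: 33 allylic alcohol
Product: 34 methyl (2E,6Z)-5-[(2R)-butan-2-yl]-4-(2-methyl-1,3-dioxolan-2-yl)-9-oxoundeca-2,6,10-trienoate
Conditions: Dess–Martin periodinane, NaHCO3, CH2Cl2, 0 °C; filtered cold and used at once
Reagents that add atoms: none
Why: Dess–Martin oxidation of the secondary allylic alcohol under neutral conditions, which should leave the β,γ-alkene out of conjugation.

Step 23
Reactants: 34 vinyl ketone
Product: 35 methyl (2E,6Z,8Z)-5-[(2R)-butan-2-yl]-9-(tert-butyldimethylsilyloxy)-4-(2-methyl-1,3-dioxolan-2-yl)undeca-2,6,8,10-tetraenoate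
Conditions: TBSOTf, Et3N, CH2Cl2, −78 °C; base-washed silica
Reagents that add atoms: tert-butyldimethylsilyl trifluoromethanesulfonate, CC(C)(C)[Si](C)(C)OS(=O)(=O)C(F)(F)F
Why: Soft enolisation toward the only α-CH2 (C4a, doubly activated) and O-silylation give the 2-siloxy diene; the enol ether with C4 cis to oxygen is expected because it avoids allylic strain with the vinyl group, as for simple alkyl vinyl ketones.

Step 24
Reactants: 35 siloxy tetraene
Product: 36 trans-fused octalin silyl enol ether: C1 2-methyl-1,3-dioxolan-2-yl, C2 (R)-sec-butyl, C3=C4, C5=C6 with OTBS on C5, C8 CO2Me; C1, C2, C4a, C8, C8a as in the target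
Conditions: Me2AlCl (2 equiv), CH2Cl2 (0.005 M), −78 → −30 °C; aq. NaHCO3
Reagents that add atoms: none
Why: Me2AlCl binds the enoate carbonyl and the 2-siloxy diene C4a=C5–C6=C7 adds to C8a=C8 in an asynchronous, polarity-matched [4+2] cycloaddition (the nucleophilic terminus C4a bonds first to the β-carbon C8a, then C7 to C8); the closest known reaction is the Lewis-acid-promoted intramolecular Diels–Alder reaction of a terminally activated deca-1,7,9-trienoate, here with a silyl dienol ether as the diene. Ring B is closed as the new cyclohexene of the cycloaddition (bonds C4a–C8a and C7–C8), and ring A is closed as the six-membered tether ring by the C4a–C8a bond across the tether C4=C3–C2–C1, whose cis alkene already holds the two ends close together. C4a and C8a are set by the transition state with the ester endo and the tether anti, which gives the trans ring fusion, and C8 follows from the E geometry of the enoate, which keeps the ester trans to C1 on ring B. The π-face is set by C1 and C2: in the half-chair of the forming ring A the dioxolanyl group at C1 should sit equatorial, on the side of the dienophile away from the diene, which places H-1 anti to H-8a and leaves the sec-butyl group pseudoaxial. The step needs face, endo and chemoselectivity: the first comes from the C1/C2 pair made in step 10, the second from the coordinated ester, and the third from the low temperature and the mild Lewis acid, under which neither the 1,5-hydrogen shift of the Z-diene nor ionisation of the dioxolane should compete.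

Step 25
Reactants: 36 octalin ester
Product: 37 C8 hydroxymethyl octalin silyl enol ether
Conditions: LiAlH4, Et2O, 0 °C
Reagents that add atoms: none
Why: Hydride reduction of the ester to the primary alcohol; the silyl enol ether and the ketal are inert to hydride, and reduction is faster than epimerisation at C8.

Step 26
Reactants: 37 primary alcohol
Product: 38 C8 (methanesulfonyloxy)methyl octalin silyl enol ether
Conditions: MsCl, Et3N, CH2Cl2, 0 °C
Reagents that add atoms: methanesulfonyl chloride, CS(=O)(=O)Cl
Why: Sulfonylation of the primary alcohol in the presence of excess amine, so no acid reaches the enol ether.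

Step 27
Reactants: 38 mesylate
Product: 39 C8 methyl octalin silyl enol ether
Conditions: LiEt3BH, THF, 0 → 50 °C
Reagents that add atoms: none
Why: SN2 displacement of the primary sulfonate by hydride gives the C8 methyl group with the configuration fixed in step 24.

Step 28
Reactants: 39 silyl enol ether
Product: 41 C5 ketone with axial C6 hydroxyl (ketal at C1 retained; all centres as in the target), via silyloxy epoxide 40 (not isolated)
Conditions: dimethyldioxirane (1.05 equiv), acetone/CH2Cl2, −78 °C; then HF·pyridine, THF, −40 → 0 °C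
Reagents that add atoms: dimethyldioxirane, CC1(C)OO1
Why: Rubottom oxidation: the electron-rich enol ether is epoxidised far faster than the C3=C4 alkene; attack on the face syn to H-4a corresponds to axial bonding at the nucleophilic carbon C6 through a chair-like transition state and is expected to be favoured, and fluoride then collapses the silyloxy epoxide to the α-hydroxy ketone with retention at C6.

Step 29
Reactants: 42 tert-butyl(but-3-yn-1-yloxy)dimethylsilane
Product: 44 ethyl (E)-5-(tert-butyldimethylsilyloxy)-3-methylpent-2-enoate, via alkenylalane 43 (not isolated)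
Conditions: Me3Al, (C5H5)2ZrCl2 (0.25 equiv), CH2Cl2, 0 °C → rt; then ClCO2Et, 0 °C → rt
Reagents that add atoms: trimethylaluminium, C[Al](C)C; ethyl chloroformate, CCOC(=O)Cl
Why: Negishi zirconium-catalysed carboalumination adds methyl and aluminium syn across the alkyne with the metal at the terminus, and acylation of the C–Al bond with retention gives the E trisubstituted enoate.

Step 30
Reactants: 44 ethyl ester
Product: 45 (E)-5-(tert-butyldimethylsilyloxy)-3-methylpent-2-enoic acid
Conditions: LiOH·H2O, THF/MeOH/H2O, rt; then pH 4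
Reagents that add atoms: lithium hydroxide, [Li+].[OH-]
Why: Saponification of the enoate; the primary silyl ether tolerates the mild hydroxide conditions.

Step 31
Reactants: 41 hydroxy ketone; 45 (E)-5-(tert-butyldimethylsilyloxy)-3-methylpent-2-enoic acid
Product: 46 C6 ester of 41 with the (E)-5-silyloxy-3-methylpent-2-enoyl group
Conditions: EDC·HCl, DMAP, CH2Cl2, 0 °C → rt
Reagents that add atoms: none
Why: Steglich acylation of the axial C6 hydroxyl; an acid without an activated γ-methylene is used so that no vinylketene can form and scramble the alkene position or geometry.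

Step 32
Reactants: 46 silyl ether
Product: 47 C6 ester with free primary alcohol in the side chain
Conditions: HF·pyridine, pyridine, THF, 0 °C
Reagents that add atoms: none
Why: Buffered fluoride removal of the primary silyl ether; ketal, enoate and α-acyloxy ketone are untouched.

Step 33
Reactants: 47 primary alcohol
Product: 49 C5 ketone with C6 (E)-4-carboxy-3-methylbut-2-enoate, via aldehyde 48 (not isolated)
Conditions: TEMPO (0.2 equiv), PhI(OAc)2 (2.2 equiv), MeCN/H2O 1:1, rt
Reagents that add atoms: water, O
Why: Oxoammonium oxidation of the primary alcohol to the aldehyde and, through its hydrate, on to the acid under near-neutral conditions; this limits enolisation of the β,γ-unsaturated aldehyde, and no other hydroxyl is present.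

Step 34
Reactants: 49 keto acid
Product: 50 C5 equatorial alcohol (C1 ketal still in place)
Conditions: NaBH4, CeCl3·7H2O, MeOH, −78 °C; AcOH quench at −78 °C
Reagents that add atoms: none
Why: Luche-type 1,2-reduction: hydride attacks C5 axially, anti to the axial C6–O bond (Felkin–Anh polar control), giving the equatorial hydroxyl cis to the ester; the cold, weakly acidic medium suppresses acyl migration to the new hydroxyl.

Step 35
Reactants: 50 hydroxy acid ketal
Product: 51 target, CNP0404452.1
Conditions: 1 M HCl, THF, rt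
Reagents that add atoms: water, O
Why: Acid-catalysed hydrolysis of the dioxolane frees the C1 acetyl group; it is kept short and cool to avoid epimerisation at C1 and acyl migration.

**Compound list**

1 | (R)-2-methylbutanoic acid | CC[C@@H](C)C(=O)O | starting material
2 | (R)-2-methylbutan-1-ol | CC[C@@H](C)CO | intermediate
3 | (R)-1-iodo-2-methylbutane | CC[C@@H](C)CI | intermediate
4 | [(R)-2-methylbutyl]triphenylphosphonium iodide | CC[C@@H](C)C[P+](c1ccccc1)(c1ccccc1)c1ccccc1.[I-] | intermediate
5 | ethyl (S)-lactate | CCOC(=O)[C@H](C)O | starting material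
6 | ethyl (S)-2-(tert-butyldimethylsilyloxy)propanoate | CCOC(=O)[C@H](C)O[Si](C)(C)C(C)(C)C | intermediate
7 | (S)-2-(tert-butyldimethylsilyloxy)propanal | C[C@H](O[Si](C)(C)C(C)(C)C)C=O | intermediate
8 | [(R)-2-methylbutylidene]triphenylphosphorane | CC[C@@H](C)C=P(c1ccccc1)(c1ccccc1)c1ccccc1 | intermediate (not isolated)
9 | tert-butyldimethylsilyl ether of (2S,3Z,5R)-5-methylhept-3-en-2-ol | CC[C@@H](C)/C=C\[C@H](C)O[Si](C)(C)C(C)(C)C | intermediate
10 | (2S,3Z,5R)-5-methylhept-3-en-2-ol | CC[C@@H](C)/C=C\[C@H](C)O | intermediate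
11 | ethyl 2-(2-methyl-1,3-dioxolan-2-yl)acetate | CCOC(=O)CC1(C)OCCO1 | starting material
12 | 2-(2-methyl-1,3-dioxolan-2-yl)acetic acid | OC(=O)CC1(C)OCCO1 | intermediate
13 | (2S,3Z,5R)-5-methylhept-3-en-2-yl 2-(2-methyl-1,3-dioxolan-2-yl)acetate | CC[C@@H](C)/C=C\[C@H](C)OC(=O)CC1(C)OCCO1 | intermediate
14 | (Z)-O-trimethylsilyl ketene acetal of 13 (dioxolanyl cis to OSiMe3) | CC[C@@H](C)/C=C\[C@H](C)O/C(O[Si](C)(C)C)=C/C1(C)OCCO1 | intermediate (not isolated)
15 | trimethylsilyl ester of 16 | CC[C@@H](C)[C@@H](/C=C/C)[C@@H](C(=O)O[Si](C)(C)C)C1(C)OCCO1 | intermediate (not isolated)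
16 | (2R,3S,4E)-3-[(2R)-butan-2-yl]-2-(2-methyl-1,3-dioxolan-2-yl)hex-4-enoic acid | CC[C@@H](C)[C@@H](/C=C/C)[C@@H](C(=O)O)C1(C)OCCO1 | intermediate
17 | (4E)-3-[(2R)-butan-2-yl]-2-(2-methyl-1,3-dioxolan-2-yl)hex-4-en-1-ol | CC[C@@H](C)[C@@H](/C=C/C)[C@@H](CO)C1(C)OCCO1 | intermediate
18 | (4E)-3-[(2R)-butan-2-yl]-2-(2-methyl-1,3-dioxolan-2-yl)hex-4-enal | CC[C@@H](C)[C@@H](/C=C/C)[C@@H](C=O)C1(C)OCCO1 | intermediate
19 | trimethyl phosphonoacetate | COC(=O)CP(=O)(OC)OC | starting material
20 | methyl (2E,6E)-5-[(2R)-butan-2-yl]-4-(2-methyl-1,3-dioxolan-2-yl)octa-2,6-dienoate | CC[C@@H](C)[C@@H](/C=C/C)[C@@H](/C=C/C(=O)OC)C1(C)OCCO1 | intermediate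
21 | ozonide (1,2,4-trioxolane) of the propenyl group of 20 | CC[C@@H](C)[C@@H](C2OOC(C)O2)[C@@H](/C=C/C(=O)OC)C1(C)OCCO1 | intermediate (not isolated)
22 | methyl (2E)-5-[(2R)-butan-2-yl]-4-(2-methyl-1,3-dioxolan-2-yl)-6-oxohex-2-enoate | CC[C@@H](C)[C@@H](C=O)[C@@H](/C=C/C(=O)OC)C1(C)OCCO1 | intermediate
23 | ethyl acetate | CCOC(C)=O | starting material
24 | acrolein | C=CC=O | starting material
25 | lithium enolate of ethyl acetate | C=C(O[Li])OCC | intermediate (not isolated)
26 | ethyl 3-hydroxypent-4-enoate (racemic) | CCOC(=O)CC(O)C=C | intermediate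
27 | ethyl 3-(tert-butyldimethylsilyloxy)pent-4-enoate | CCOC(=O)CC(O[Si](C)(C)C(C)(C)C)C=C | intermediate
28 | 3-(tert-butyldimethylsilyloxy)pent-4-en-1-ol | OCCC(O[Si](C)(C)C(C)(C)C)C=C | intermediate
29 | tert-butyl[(5-iodopent-1-en-3-yl)oxy]dimethylsilane | ICCC(O[Si](C)(C)C(C)(C)C)C=C | intermediate
30 | [3-(tert-butyldimethylsilyloxy)pent-4-en-1-yl]triphenylphosphonium iodide | C=CC(O[Si](C)(C)C(C)(C)C)CC[P+](c1ccccc1)(c1ccccc1)c1ccccc1.[I-] | intermediate
31 | [3-(tert-butyldimethylsilyloxy)pent-4-en-1-ylidene]triphenylphosphorane | C=CC(O[Si](C)(C)C(C)(C)C)CC=P(c1ccccc1)(c1ccccc1)c1ccccc1 | intermediate (not isolated)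
32 | methyl (2E,6Z)-5-[(2R)-butan-2-yl]-9-(tert-butyldimethylsilyloxy)-4-(2-methyl-1,3-dioxolan-2-yl)undeca-2,6,10-trienoate (C9 epimers) | CC[C@@H](C)[C@@H](/C=C\CC(O[Si](C)(C)C(C)(C)C)C=C)[C@@H](/C=C/C(=O)OC)C1(C)OCCO1 | intermediate
33 | methyl (2E,6Z)-5-[(2R)-butan-2-yl]-9-hydroxy-4-(2-methyl-1,3-dioxolan-2-yl)undeca-2,6,10-trienoate (C9 epimers) | CC[C@@H](C)[C@@H](/C=C\CC(O)C=C)[C@@H](/C=C/C(=O)OC)C1(C)OCCO1 | intermediate
34 | methyl (2E,6Z)-5-[(2R)-butan-2-yl]-4-(2-methyl-1,3-dioxolan-2-yl)-9-oxoundeca-2,6,10-trienoate | CC[C@@H](C)[C@@H](/C=C\CC(=O)C=C)[C@@H](/C=C/C(=O)OC)C1(C)OCCO1 | intermediate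
35 | methyl (2E,6Z,8Z)-5-[(2R)-butan-2-yl]-9-(tert-butyldimethylsilyloxy)-4-(2-methyl-1,3-dioxolan-2-yl)undeca-2,6,8,10-tetraenoate | CC[C@@H](C)[C@@H](/C=C\C=C(/O[Si](C)(C)C(C)(C)C)C=C)[C@@H](/C=C/C(=O)OC)C1(C)OCCO1 | intermediate (key-step precursor)
36 | trans-octalin silyl enol ether with C8 methyl ester and C1 ketal | CC[C@@H](C)[C@H]1C=C[C@H]2C(O[Si](C)(C)C(C)(C)C)=CC[C@@H](C(=O)OC)[C@@H]2[C@H]1C3(C)OCCO3 | intermediate (key-step product)
37 | C8 hydroxymethyl analogue of 36 | CC[C@@H](C)[C@H]1C=C[C@H]2C(O[Si](C)(C)C(C)(C)C)=CC[C@@H](CO)[C@@H]2[C@H]1C3(C)OCCO3 | intermediate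
38 | C8 (methanesulfonyloxy)methyl analogue of 36 | CC[C@@H](C)[C@H]1C=C[C@H]2C(O[Si](C)(C)C(C)(C)C)=CC[C@@H](COS(C)(=O)=O)[C@@H]2[C@H]1C3(C)OCCO3 | intermediate
39 | C8 methyl octalin silyl enol ether | CC[C@@H](C)[C@H]1C=C[C@H]2C(O[Si](C)(C)C(C)(C)C)=CC[C@@H](C)[C@@H]2[C@H]1C3(C)OCCO3 | intermediate
40 | 5-silyloxy 5,6-epoxide of 39 (oxygen syn to H-4a) | CC[C@@H](C)[C@H]1C=C[C@H]2[C@]4(O[Si](C)(C)C(C)(C)C)O[C@@H]4C[C@@H](C)[C@@H]2[C@H]1C3(C)OCCO3 | intermediate (not isolated)
41 | C5 ketone with axial C6 hydroxyl, C1 ketal | CC[C@@H](C)[C@H]1C=C[C@H]2C(=O)[C@H](O)C[C@@H](C)[C@@H]2[C@H]1C3(C)OCCO3 | intermediate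
42 | tert-butyl(but-3-yn-1-yloxy)dimethylsilane | C#CCCO[Si](C)(C)C(C)(C)C | starting material
43 | (E)-alkenyldimethylalane from 42 (methyl and aluminium cis) | C/C(CCO[Si](C)(C)C(C)(C)C)=C\[Al](C)C | intermediate (not isolated)
44 | ethyl (E)-5-(tert-butyldimethylsilyloxy)-3-methylpent-2-enoate | CCOC(=O)/C=C(\C)CCO[Si](C)(C)C(C)(C)C | intermediate
45 | (E)-5-(tert-butyldimethylsilyloxy)-3-methylpent-2-enoic acid | OC(=O)/C=C(\C)CCO[Si](C)(C)C(C)(C)C | intermediate
46 | C6 (E)-5-(tert-butyldimethylsilyloxy)-3-methylpent-2-enoate of 41 | CC[C@@H](C)[C@H]1C=C[C@H]2C(=O)[C@H](OC(=O)/C=C(\C)CCO[Si](C)(C)C(C)(C)C)C[C@@H](C)[C@@H]2[C@H]1C3(C)OCCO3 | intermediate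
47 | C6 (E)-5-hydroxy-3-methylpent-2-enoate of 41 | CC[C@@H](C)[C@H]1C=C[C@H]2C(=O)[C@H](OC(=O)/C=C(\C)CCO)C[C@@H](C)[C@@H]2[C@H]1C3(C)OCCO3 | intermediate
48 | C6 (E)-3-methyl-5-oxopent-2-enoate of 41 | CC[C@@H](C)[C@H]1C=C[C@H]2C(=O)[C@H](OC(=O)/C=C(\C)CC=O)C[C@@H](C)[C@@H]2[C@H]1C3(C)OCCO3 | intermediate (not isolated)
49 | C5 ketone with C6 (E)-4-carboxy-3-methylbut-2-enoate, C1 ketal | CC[C@@H](C)[C@H]1C=C[C@H]2C(=O)[C@H](OC(=O)/C=C(\C)CC(=O)O)C[C@@H](C)[C@@H]2[C@H]1C3(C)OCCO3 | intermediate
50 | C5 alcohol with C6 (E)-4-carboxy-3-methylbut-2-enoate, C1 ketal | CC[C@@H](C)[C@H]1C=C[C@H]2[C@H](O)[C@H](OC(=O)/C=C(\C)CC(=O)O)C[C@@H](C)[C@@H]2[C@H]1C3(C)OCCO3 | intermediate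
51 | CNP0404452.1 | CC[C@@H](C)[C@H]1C=C[C@H]2[C@H](O)[C@H](OC(=O)/C=C(\C)CC(=O)O)C[C@@H](C)[C@@H]2[C@H]1C(C)=O | target

**Step count and risks**

Total step count: 35. Longest linear sequence: 25 steps (1–3, 6, 7, 9–14, 20–28, 31–35, from acid 1).

Steps most likely to fail:

1. Step 24 (key cycloaddition). What may go wrong: attack on the wrong π-face or exo closure; ionisation of the dioxolane by the Lewis acid with Mukaiyama-type attack of C4a on the ketal carbon; or a stepwise Michael addition that stops after the C4a–C8a bond. Fallback: set out from vinyl ketone 34 and run the same two bond formations as an anionic intramolecular double Michael reaction. LiN(SiMe3)2 in THF at −78 °C forms the cross-conjugated dienolate; its C4a adds to the enoate at C8a, and the resulting ester enolate adds to the vinyl ketone at C7. This gives the C5–C6 lithium enolate F1, which is silylated in the same flask with TBSCl to return to the route at 36.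

2. Step 28 (Rubottom oxidation). What may go wrong: poor facial selectivity of the epoxidation, or preferential attack from the face anti to H-4a, since both faces of the enol ether carry only hydrogens. Fallback: set out from 39 and accept the other face. The epimeric silyloxy epoxide F2 collapses with HF·pyridine to the equatorial C6 ketol F3. F3 is then esterified with acid 45 under Mitsunobu conditions (PPh3, diisopropyl azodicarboxylate, toluene, 0 °C → rt), where the carboxylate displaces the activated hydroxyl with inversion and gives the axial ester, returning to the route at 46. If both ketols form, each is taken on by its own esterification.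

3. Step 20 (Z-Wittig on aldehyde 22). What may go wrong: base-induced epimerisation at C2 of the α-branched aldehyde, conjugate addition of the ylide to the enoate, or eroded Z selectivity. Fallback: change the order so that no enoate is present when the ylide is used. Set out from alcohol 17; ozonolysis (O3, then PPh3) gives ozonide F4 and, after reduction, the five-membered lactol F5. Wittig reaction of F5 with an excess of ylide 31 gives the Z-alkenyl primary alcohol F6. Dess–Martin oxidation gives aldehyde F7, and the Masamune–Roush olefination with 19 returns to the route at 32.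

**Further compounds**

F1 | step 24 | C5–C6 lithium enolate of the trans-octalin C8 ester (double Michael product) | CC[C@@H](C)[C@H]1C=C[C@H]2C(O[Li])=CC[C@@H](C(=O)OC)[C@@H]2[C@H]1C3(C)OCCO3
F2 | step 28 | 5-silyloxy 5,6-epoxide of 39 with oxygen anti to H-4a | CC[C@@H](C)[C@H]1C=C[C@H]2[C@@]4(O[Si](C)(C)C(C)(C)C)O[C@H]4C[C@@H](C)[C@@H]2[C@H]1C3(C)OCCO3
F3 | step 28 | C5 ketone with equatorial C6 hydroxyl (C6 epimer of 41) | CC[C@@H](C)[C@H]1C=C[C@H]2C(=O)[C@@H](O)C[C@@H](C)[C@@H]2[C@H]1C3(C)OCCO3
F4 | step 20 | ozonide of the propenyl group of 17 | CC[C@@H](C)[C@@H](C2OOC(C)O2)[C@@H](CO)C1(C)OCCO1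
F5 | step 20 | 3-[(2R)-butan-2-yl]-4-(2-methyl-1,3-dioxolan-2-yl)tetrahydrofuran-2-ol (lactol, anomer mixture) | CC[C@@H](C)[C@H]2C(O)OC[C@H]2C1(C)OCCO1
F6 | step 20 | (4Z)-3-[(2R)-butan-2-yl]-7-(tert-butyldimethylsilyloxy)-2-(2-methyl-1,3-dioxolan-2-yl)nona-4,8-dien-1-ol | CC[C@@H](C)[C@@H](/C=C\CC(O[Si](C)(C)C(C)(C)C)C=C)[C@@H](CO)C1(C)OCCO1
F7 | step 20 | (4Z)-3-[(2R)-butan-2-yl]-7-(tert-butyldimethylsilyloxy)-2-(2-methyl-1,3-dioxolan-2-yl)nona-4,8-dienal | CC[C@@H](C)[C@@H](/C=C\CC(O[Si](C)(C)C(C)(C)C)C=C)[C@@H](C=O)C1(C)OCCO1
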